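**Retrosynthetic overview**

1. Target 33 comes from dodecamethyl ether 32 by cleavage of all twelve methyl ethers in the last step.
2. The strategy rests on ring D, a 1,3,4,5-tetraoxygenated benzene: aryloxy at C1 (to ring C) and at C5 (to ring E), hydroxyls at C3 and C4, hydrogens at C2 and C6. It is the only ring formed, and it is formed last, by benzannulation of ethynyl ether 18 (rings A–B–C) with cyclobutenone 27 (ring E), which makes bonds C2–C3, C1–C6 and C3–C4.
3. Cyclobutenone 27 comes from diisopropyl squarate 19: semisquaric chloride 23 takes up ring E phenol 24 by vinylogous acyl substitution, and carbonyl reduction and O-methylation follow.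
4. Ethynyl ether 18 comes from phenol 12 and trichloroethylene 13. Phenol 12 comes from two rounds of SNAr on a fluorobenzaldehyde followed by Baeyer–Villiger oxidation, first ring A phenol 1 with ring B aldehyde 2, then with ring C aldehyde 9. Rings A, B, C and E are bought as arenes.

Key step: step 14

Remark on the chemistry: the target is achiral, so 20, 26, 27 and the transient sp3 centres of 8, 29 and 31 are carried as racemates. Fluoroarenes 2 and 6 and squarate 19 are taken to be catalogue compounds. Chloride 23, aryl ester 25 and ynol ether 18 are used directly after work-up.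

**Route**

Step 1
Reactants: 1 2,4,6-trimethoxyphenol; 2 4-fluoro-2,6-dimethoxybenzaldehyde
Product: 3 2,6-dimethoxy-4-(2,4,6-trimethoxyphenoxy)benzaldehyde
Conditions: K2CO3, DMF, 100 °C, Ar
Reagents that add atoms: none
Why: Nucleophilic aromatic substitution (SNAr) should proceed because the para-formyl group stabilises the Meisenheimer adduct and fluoride leaves, while both methoxy groups sit meta to fluorine and do not deactivate the reacting carbon.

Step 2
Reactants: 3 2,6-dimethoxy-4-(2,4,6-trimethoxyphenoxy)benzaldehyde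
Product: 5 2,6-dimethoxy-4-(2,4,6-trimethoxyphenoxy)phenol, via aryl formate 4 (not isolated)
Conditions: mCPBA, CH2Cl2, 0 °C → rt; aq. NaHCO3 wash; then K2CO3 (cat.), MeOH, rt
Reagents that add atoms: mCPBA (3-chloroperoxybenzoic acid), OOC(=O)c1cccc(Cl)c1
Why: In this Baeyer–Villiger (Dakin-type) oxidation the electron-rich 2,6-dimethoxyaryl group should migrate in preference to hydride, and mild methanolysis of the formate then frees the phenol.

Step 3
Reactants: 6 5-fluoro-1,2,3-trimethoxybenzene
Product: 9 6-fluoro-2,3,4-trimethoxybenzaldehyde, via aryllithium 7 (not isolated), via lithium hemiaminal alkoxide 8 (not isolated)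
Conditions: n-BuLi, THF, −78 °C; DMF, −78 → 0 °C; 1 M HCl
Reagents that add atoms: DMF (N,N-dimethylformamide), CN(C)C=O
Why: Directed ortho-metalation should give one aldehyde because the only two ring hydrogens are equivalent and each is flanked by fluorine and methoxy; the aryllithium is held at −78 °C to prevent loss of LiF to an aryne before formylation.

Step 4
Reactants: 5 2,6-dimethoxy-4-(2,4,6-trimethoxyphenoxy)phenol; 9 6-fluoro-2,3,4-trimethoxybenzaldehyde
Product: 10 6-[2,6-dimethoxy-4-(2,4,6-trimethoxyphenoxy)phenoxy]-2,3,4-trimethoxybenzaldehyde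
Conditions: Cs2CO3, DMSO, 120 °C, Ar
Reagents that add atoms: none
Why: SNAr with ortho-formyl activation should displace fluoride by the caesium phenoxide of 5, the loosely paired phenoxide in DMSO and heat compensating for the hindered nucleophile and the para-methoxy donor.

Step 5
Reactants: 10 6-[2,6-dimethoxy-4-(2,4,6-trimethoxyphenoxy)phenoxy]-2,3,4-trimethoxybenzaldehyde
Product: 12 6-[2,6-dimethoxy-4-(2,4,6-trimethoxyphenoxy)phenoxy]-2,3,4-trimethoxyphenol, via aryl formate 11 (not isolated)
Conditions: mCPBA, CH2Cl2, 0 °C → rt; aq. NaHCO3 wash; then K2CO3 (cat.), MeOH, rt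
Reagents that add atoms: mCPBA (3-chloroperoxybenzoic acid), OOC(=O)c1cccc(Cl)c1
Why: The same Baeyer–Villiger (Dakin-type) oxidation should turn the aldehyde that activated the SNAr into the C2 hydroxyl of ring C by aryl migration and formate methanolysis.

Step 6
Reactants: 12 6-[2,6-dimethoxy-4-(2,4,6-trimethoxyphenoxy)phenoxy]-2,3,4-trimethoxyphenol; 13 trichloroethylene
Product: 15 2-[(E)-1,2-dichloroethenyloxy]-1-[2,6-dimethoxy-4-(2,4,6-trimethoxyphenoxy)phenoxy]-3,4,5-trimethoxybenzene, via dichloroacetylene 14 (not isolated)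
Conditions: K2CO3, DMF, 70 °C
Reagents that add atoms: none
Why: Base-mediated elimination–addition should work because carbonate turns trichloroethylene into dichloroacetylene, a small linear electrophile that the doubly ortho-substituted phenoxide can still reach, and anti addition gives the (E)-dichlorovinyl ether.

Step 7
Reactants: 15 2-[(E)-1,2-dichloroethenyloxy]-1-[2,6-dimethoxy-4-(2,4,6-trimethoxyphenoxy)phenoxy]-3,4,5-trimethoxybenzene
Product: 18 2-(ethynyloxy)-1-[2,6-dimethoxy-4-(2,4,6-trimethoxyphenoxy)phenoxy]-3,4,5-trimethoxybenzene, via chloroethynyl ether 16 (not isolated), via lithium acetylide 17 (not isolated)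
Conditions: n-BuLi (2.2 equiv), THF, −78 → −40 °C; H2O, −78 °C
Reagents that add atoms: none
Why: β-Elimination of HCl followed by chlorine–lithium exchange and protonation of the acetylide should give the terminal aryl ynol ether, since at −78 °C removal of the vinyl hydrogen is much faster than lithiation of the methoxyarenes.

Step 8
Reactants: 19 3,4-di(propan-2-yloxy)cyclobut-3-ene-1,2-dione (diisopropyl squarate)
Product: 21 3-(propan-2-yloxy)cyclobut-3-ene-1,2-dione, via hydroxycyclobutenone 20 (not isolated)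
Conditions: LiAlH(OtBu)3, THF, −78 → 0 °C; then conc. HCl, CH2Cl2, rt
Reagents that add atoms: water (from the aqueous acid), O
Why: Hydride 1,2-reduction of one squarate carbonyl gives racemic hydroxycyclobutenone 20; acid should then ionise the C4 hydroxyl to an alkoxy-stabilised cyclobutenyl cation, which is hydrolysed at the isopropoxy-bearing carbon with loss of propan-2-ol, an allylic transposition that leaves the semisquarate with hydrogen on the ring.

Step 9
Reactants: 21 3-(propan-2-yloxy)cyclobut-3-ene-1,2-dione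
Product: 22 3-hydroxycyclobut-3-ene-1,2-dione (semisquaric acid)
Conditions: aq. HCl (2 M), THF, 50 °C; concentrate, dry azeotropically (PhMe)
Reagents that add atoms: water, O
Why: Acid hydrolysis of the vinylogous ester by addition–elimination of water should free the strongly acidic vinylogous carboxylic acid, which is recovered by evaporation because it is water-soluble.

Step 10
Reactants: 22 3-hydroxycyclobut-3-ene-1,2-dione (semisquaric acid)
Product: 23 3-chlorocyclobut-3-ene-1,2-dione (semisquaric chloride)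
Conditions: (COCl)2, DMF (cat.), CH2Cl2, 0 °C → rt
Reagents that add atoms: oxalyl chloride, ClC(=O)C(Cl)=O
Why: Vilsmeier-type activation should convert the vinylogous acid into the vinylogous acid chloride just as a carboxylic acid gives an acyl chloride, with CO, CO2 and HCl leaving as gases.

Step 11
Reactants: 23 3-chlorocyclobut-3-ene-1,2-dione (semisquaric chloride); 24 3,4,5-trimethoxyphenol
Product: 25 3-(3,4,5-trimethoxyphenoxy)cyclobut-3-ene-1,2-dione
Conditions: 2,6-lutidine, CH2Cl2, −78 → 0 °C, Ar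
Reagents that add atoms: none
Why: Vinylogous acyl substitution (addition–elimination at the chlorine-bearing carbon) should attach ring E through oxygen, since without a Lewis acid and with a hindered amine base the phenol reacts at oxygen, not by Friedel–Crafts attack of its ring.

Step 12
Reactants: 25 3-(3,4,5-trimethoxyphenoxy)cyclobut-3-ene-1,2-dione
Product: 26 rac-4-hydroxy-3-(3,4,5-trimethoxyphenoxy)cyclobut-2-en-1-one
Conditions: LiAlH(OtBu)3 (1.0 equiv), THF, −78 °C; aq. NH4Cl
Reagents that add atoms: none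
Why: Hydride 1,2-reduction should take place at the carbonyl next to the aryloxy-bearing carbon, because the other carbonyl is deactivated as a vinylogous ester and the bulky hydride at −78 °C disfavours conjugate displacement of the aryloxide; the carbinol centre forms as the racemate, which suffices because it later becomes an aromatic carbon.

Step 13
Reactants: 26 rac-4-hydroxy-3-(3,4,5-trimethoxyphenoxy)cyclobut-2-en-1-one
Product: 27 rac-4-methoxy-3-(3,4,5-trimethoxyphenoxy)cyclobut-2-en-1-one
Conditions: MeI (excess), Ag2O, 4 Å MS, MeCN, rt, dark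
Reagents that add atoms: iodomethane, CI
Why: Purdie O-methylation under nearly neutral conditions should etherify the secondary hydroxyl without base-induced opening of the strained ring or loss of the aryloxy group, and the racemic centre is not touched.

Step 14
Reactants: 18 2-(ethynyloxy)-1-[2,6-dimethoxy-4-(2,4,6-trimethoxyphenoxy)phenoxy]-3,4,5-trimethoxybenzene; 27 rac-4-methoxy-3-(3,4,5-trimethoxyphenoxy)cyclobut-2-en-1-one
Product: 32 5-{6-[2,6-dimethoxy-4-(2,4,6-trimethoxyphenoxy)phenoxy]-2,3,4-trimethoxyphenoxy}-2-methoxy-3-(3,4,5-trimethoxyphenoxy)phenol, via vinylketene 28 (not isolated), via vinylcyclobutenone 29 (not isolated), via dienylketene 30 (not isolated), via cyclohexadienone 31 (not isolated)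
Conditions: PhMe, 80 → 110 °C, Ar, 27 (1.5 equiv)
Reagents that add atoms: none
Why: Danheiser benzannulation: 27 should undergo 4π electrocyclic opening (methoxy rotating outward) to vinylketene 28, whose ketene C=C adds [2+2] to ynol ether 18 to give vinylcyclobutenone 29, and a second 4π opening to dienylketene 30, 6π electrocyclisation to cyclohexadienone 31 and enolisation then deliver phenol 32. The closest known reaction type is the thermal benzannulation of cyclobutenones with alkoxy- and siloxyacetylenes to resorcinol monoethers. Ring D is closed by the disrotatory 6π electrocyclisation that joins the ketene carbon (C3 of ring D) to the methoxy-bearing terminus (C4), after the [2+2] step has made C2–C3 and C1–C6. No stereocentre remains, because the racemic centre of 27 and the sp3 centres of 29 and 31 all become aromatic carbons. The step needs the regiochemistry of the ketene–alkyne addition, which the polarisation of the partners should secure (nucleophilic CH terminus of 18 to the electrophilic ketene carbonyl carbon, so that the ring C aryloxy group ends meta to the new hydroxyl). It also needs capture of 28 by 18 to outrun ketene dimerisation, for which the electron-rich ynol ether and the excess of 27 are relied on.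

Step 15
Reactants: 32 5-{6-[2,6-dimethoxy-4-(2,4,6-trimethoxyphenoxy)phenoxy]-2,3,4-trimethoxyphenoxy}-2-methoxy-3-(3,4,5-trimethoxyphenoxy)phenol
Product: 33 5-{6-[2,6-dihydroxy-4-(2,4,6-trihydroxyphenoxy)phenoxy]-2,3,4-trihydroxyphenoxy}-3-(3,4,5-trihydroxyphenoxy)benzene-1,2-diol
Conditions: BBr3 (excess), CH2Cl2, −78 °C → rt; H2O, 0 °C, Ar
Reagents that add atoms: none
Why: Lewis acid O-demethylation should remove all twelve methyl groups, since BBr3 coordinates each methoxy oxygen and bromide takes the methyl by SN2 while diaryl ether C–O bonds are left intact; hydrolysis of the aryl borates under argon frees the oxidation-sensitive polyphenol.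

**Compound list**

1 | 2,4,6-trimethoxyphenol | COc1cc(OC)c(O)c(OC)c1 | starting material
2 | 4-fluoro-2,6-dimethoxybenzaldehyde | COc1cc(F)cc(OC)c1C=O | starting material
3 | 2,6-dimethoxy-4-(2,4,6-trimethoxyphenoxy)benzaldehyde | COc1cc(OC)cc(OC)c1Oc1cc(OC)c(C=O)c(OC)c1 | intermediate
4 | 2,6-dimethoxy-4-(2,4,6-trimethoxyphenoxy)phenyl formate | COc1cc(OC)cc(OC)c1Oc1cc(OC)c(OC=O)c(OC)c1 | intermediate
5 | 2,6-dimethoxy-4-(2,4,6-trimethoxyphenoxy)phenol | COc1cc(OC)cc(OC)c1Oc1cc(OC)c(O)c(OC)c1 | intermediate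
6 | 5-fluoro-1,2,3-trimethoxybenzene | COc1cc(F)cc(OC)c1OC | starting material
7 | (6-fluoro-2,3,4-trimethoxyphenyl)lithium | [Li]c1c(F)cc(OC)c(OC)c1OC | intermediate
8 | lithium (dimethylamino)(6-fluoro-2,3,4-trimethoxyphenyl)methanolate, racemic | CN(C)C(O[Li])c1c(F)cc(OC)c(OC)c1OC | intermediate
9 | 6-fluoro-2,3,4-trimethoxybenzaldehyde | COc1cc(F)c(C=O)c(OC)c1OC | intermediate
10 | 6-[2,6-dimethoxy-4-(2,4,6-trimethoxyphenoxy)phenoxy]-2,3,4-trimethoxybenzaldehyde | COc1cc(OC)cc(OC)c1Oc1cc(OC)c(Oc2cc(OC)c(OC)c(OC)c2C=O)c(OC)c1 | intermediate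
11 | 6-[2,6-dimethoxy-4-(2,4,6-trimethoxyphenoxy)phenoxy]-2,3,4-trimethoxyphenyl formate | COc1cc(OC)cc(OC)c1Oc1cc(OC)c(Oc2cc(OC)c(OC)c(OC)c2OC=O)c(OC)c1 | intermediate
12 | 6-[2,6-dimethoxy-4-(2,4,6-trimethoxyphenoxy)phenoxy]-2,3,4-trimethoxyphenol | COc1cc(OC)cc(OC)c1Oc1cc(OC)c(Oc2cc(OC)c(OC)c(OC)c2O)c(OC)c1 | intermediate
13 | trichloroethylene | ClC=C(Cl)Cl | starting material
14 | dichloroacetylene | ClC#CCl | intermediate
15 | 2-[(E)-1,2-dichloroethenyloxy]-1-[2,6-dimethoxy-4-(2,4,6-trimethoxyphenoxy)phenoxy]-3,4,5-trimethoxybenzene | COc1cc(OC)cc(OC)c1Oc1cc(OC)c(Oc2cc(OC)c(OC)c(OC)c2O/C(Cl)=C\Cl)c(OC)c1 | intermediate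
16 | 2-(chloroethynyloxy)-1-[2,6-dimethoxy-4-(2,4,6-trimethoxyphenoxy)phenoxy]-3,4,5-trimethoxybenzene | COc1cc(OC)cc(OC)c1Oc1cc(OC)c(Oc2cc(OC)c(OC)c(OC)c2OC#CCl)c(OC)c1 | intermediate
17 | lithium acetylide of 18, ({6-[2,6-dimethoxy-4-(2,4,6-trimethoxyphenoxy)phenoxy]-2,3,4-trimethoxyphenoxy}ethynyl)lithium | COc1cc(OC)cc(OC)c1Oc1cc(OC)c(Oc2cc(OC)c(OC)c(OC)c2OC#C[Li])c(OC)c1 | intermediate
18 | 2-(ethynyloxy)-1-[2,6-dimethoxy-4-(2,4,6-trimethoxyphenoxy)phenoxy]-3,4,5-trimethoxybenzene | COc1cc(OC)cc(OC)c1Oc1cc(OC)c(Oc2cc(OC)c(OC)c(OC)c2OC#C)c(OC)c1 | intermediate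
19 | 3,4-di(propan-2-yloxy)cyclobut-3-ene-1,2-dione (diisopropyl squarate) | CC(C)OC1=C(OC(C)C)C(=O)C1=O | starting material
20 | rac-4-hydroxy-2,3-di(propan-2-yloxy)cyclobut-2-en-1-one | CC(C)OC1=C(OC(C)C)C(O)C1=O | intermediate
21 | 3-(propan-2-yloxy)cyclobut-3-ene-1,2-dione | CC(C)OC1=CC(=O)C1=O | intermediate
22 | 3-hydroxycyclobut-3-ene-1,2-dione (semisquaric acid) | OC1=CC(=O)C1=O | intermediate
23 | 3-chlorocyclobut-3-ene-1,2-dione (semisquaric chloride) | ClC1=CC(=O)C1=O | intermediate
24 | 3,4,5-trimethoxyphenol | COc1cc(O)cc(OC)c1OC | starting material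
25 | 3-(3,4,5-trimethoxyphenoxy)cyclobut-3-ene-1,2-dione | COc1cc(OC2=CC(=O)C2=O)cc(OC)c1OC | intermediate
26 | rac-4-hydroxy-3-(3,4,5-trimethoxyphenoxy)cyclobut-2-en-1-one | COc1cc(OC2=CC(=O)C2O)cc(OC)c1OC | intermediate
27 | rac-4-methoxy-3-(3,4,5-trimethoxyphenoxy)cyclobut-2-en-1-one | COC1C(Oc2cc(OC)c(OC)c(OC)c2)=CC1=O | intermediate
28 | (3Z)-4-methoxy-3-(3,4,5-trimethoxyphenoxy)buta-1,3-dien-1-one | O=C=C/C(Oc1cc(OC)c(OC)c(OC)c1)=C/OC | intermediate
29 | rac-3-{6-[2,6-dimethoxy-4-(2,4,6-trimethoxyphenoxy)phenoxy]-2,3,4-trimethoxyphenoxy}-4-[(Z)-2-methoxy-1-(3,4,5-trimethoxyphenoxy)ethenyl]cyclobut-2-en-1-one | O=C1C=C(Oc2c(OC)c(OC)c(OC)cc2Oc2c(OC)cc(Oc3c(OC)cc(OC)cc3OC)cc2OC)C1/C(Oc1cc(OC)c(OC)c(OC)c1)=C/OC | intermediate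
30 | (3E,5Z)-3-{6-[2,6-dimethoxy-4-(2,4,6-trimethoxyphenoxy)phenoxy]-2,3,4-trimethoxyphenoxy}-6-methoxy-5-(3,4,5-trimethoxyphenoxy)hexa-1,3,5-trien-1-one | O=C=C/C(Oc1c(OC)c(OC)c(OC)cc1Oc1c(OC)cc(Oc2c(OC)cc(OC)cc2OC)cc1OC)=C\C(Oc1cc(OC)c(OC)c(OC)c1)=C\OC | intermediate
31 | rac-3-{6-[2,6-dimethoxy-4-(2,4,6-trimethoxyphenoxy)phenoxy]-2,3,4-trimethoxyphenoxy}-6-methoxy-5-(3,4,5-trimethoxyphenoxy)cyclohexa-2,4-dien-1-one | O=C1C=C(Oc2c(OC)c(OC)c(OC)cc2Oc2c(OC)cc(Oc3c(OC)cc(OC)cc3OC)cc2OC)C=C(Oc2cc(OC)c(OC)c(OC)c2)C1OC | intermediate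
32 | 5-{6-[2,6-dimethoxy-4-(2,4,6-trimethoxyphenoxy)phenoxy]-2,3,4-trimethoxyphenoxy}-2-methoxy-3-(3,4,5-trimethoxyphenoxy)phenol | COc1cc(OC)cc(OC)c1Oc1cc(OC)c(Oc2cc(OC)c(OC)c(OC)c2Oc2cc(O)c(OC)c(Oc3cc(OC)c(OC)c(OC)c3)c2)c(OC)c1 | intermediate
33 | 5-{6-[2,6-dihydroxy-4-(2,4,6-trihydroxyphenoxy)phenoxy]-2,3,4-trihydroxyphenoxy}-3-(3,4,5-trihydroxyphenoxy)benzene-1,2-diol | Oc1cc(O)c(Oc2cc(O)c(Oc3cc(O)c(O)c(O)c3Oc3cc(O)c(O)c(Oc4cc(O)c(O)c(O)c4)c3)c(O)c2)c(O)c1 | target

**Step count and risks**

Total: 15 steps. Longest linear sequence: 8 steps (1, 2, 4, 5, 6, 7, 14, 15; the ring E branch 8–13, 14, 15 is equally long).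

Steps most likely to fail:

Step 14. The vinylketene released from 27 may dimerise, or acylate the phenol as it forms, faster than it adds to the hindered and only moderately nucleophilic aryl ynol ether, and the ynol ether may oligomerise on heating. The fallback brings ring D in preformed and joins it by two copper-mediated ether couplings; it sets out from phenol 12 and comes back at target 33. Catalogue 5-bromo-2,3-dimethoxyphenol and (3,4,5-trimethoxyphenyl)boronic acid under Chan–Lam conditions (Cu(OAc)2, pyridine, 4 Å MS, CH2Cl2, air) should give 5-bromo-1,2-dimethoxy-3-(3,4,5-trimethoxyphenoxy)benzene F1. Ullmann coupling of 12 with F1 (CuI, picolinic acid, K3PO4, DMSO, 100 °C) should give the tridecamethyl ether 1-{6-[2,6-dimethoxy-4-(2,4,6-trimethoxyphenoxy)phenoxy]-2,3,4-trimethoxyphenoxy}-3,4-dimethoxy-5-(3,4,5-trimethoxyphenoxy)benzene F2, which BBr3 in CH2Cl2 would demethylate to 33.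

Step 12. Hydride may add in conjugate fashion and expel the aryloxide, or reduce both carbonyls, so that the hydroxycyclobutenone is not obtained cleanly. The fallback builds the four-membered ring with its substituents already in place by a ketene–alkyne cycloaddition; it sets out from phenol 24 and trichloroethylene 13 and comes back at cyclobutenone 27. Phenol 24 and 13 (K2CO3, DMF, 70 °C, as in step 6) should give 5-[(E)-1,2-dichloroethenyloxy]-1,2,3-trimethoxybenzene F3. n-BuLi (2.2 equiv, THF, −78 °C) should eliminate HCl to 5-(chloroethynyloxy)-1,2,3-trimethoxybenzene F4 and exchange chlorine for lithium to give [(3,4,5-trimethoxyphenoxy)ethynyl]lithium F5, and water then gives 5-(ethynyloxy)-1,2,3-trimethoxybenzene F6. Slow addition of methoxyacetyl chloride to Et3N and F6 (CH2Cl2, 0 °C → rt) releases methoxyketene F7, whose [2+2] cycloaddition, carbonyl carbon to the CH terminus of the ynol ether, should give 27 directly.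

Step 4. Addition of the doubly ortho-substituted phenoxide to a ring deactivated by its para-methoxy group may be so slow that aldehyde degradation or phenoxide-induced demethylation takes over. The fallback replaces the uncatalysed substitution by a copper-catalysed aryl ether coupling on the bromo analogue; it sets out from phenol 5 and comes back at aldehyde 10. Rieche formylation (Cl2CHOMe, TiCl4, CH2Cl2, 0 °C) of catalogue 5-bromo-1,2,3-trimethoxybenzene should give 6-bromo-2,3,4-trimethoxybenzaldehyde F8, whose two free ring positions are equivalent. Ullmann coupling of 5 with F8 (CuI, picolinic acid, K3PO4, DMSO, 90 °C), helped by the ortho-formyl group, should then give 10.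

**Further compounds**

F1 | step 14 | 5-bromo-1,2-dimethoxy-3-(3,4,5-trimethoxyphenoxy)benzene | COc1cc(Br)cc(Oc2cc(OC)c(OC)c(OC)c2)c1OC
F2 | step 14 | 1-{6-[2,6-dimethoxy-4-(2,4,6-trimethoxyphenoxy)phenoxy]-2,3,4-trimethoxyphenoxy}-3,4-dimethoxy-5-(3,4,5-trimethoxyphenoxy)benzene | COc1cc(OC)cc(OC)c1Oc1cc(OC)c(Oc2cc(OC)c(OC)c(OC)c2Oc2cc(OC)c(OC)c(Oc3cc(OC)c(OC)c(OC)c3)c2)c(OC)c1
F3 | step 12 | 5-[(E)-1,2-dichloroethenyloxy]-1,2,3-trimethoxybenzene | COc1cc(O/C(Cl)=C\Cl)cc(OC)c1OC
F4 | step 12 | 5-(chloroethynyloxy)-1,2,3-trimethoxybenzene | COc1cc(OC#CCl)cc(OC)c1OC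
F5 | step 12 | [(3,4,5-trimethoxyphenoxy)ethynyl]lithium | COc1cc(OC#C[Li])cc(OC)c1OC
F6 | step 12 | 5-(ethynyloxy)-1,2,3-trimethoxybenzene | COc1cc(OC#C)cc(OC)c1OC
F7 | step 12 | methoxyketene | COC=C=O
F8 | step 4 | 6-bromo-2,3,4-trimethoxybenzaldehyde | COc1cc(Br)c(C=O)c(OC)c1OC
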